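(The readings come from a simulation with made-up constants, noise included.)

**Age rule.** Read epsilon and gamma as one curve Y(a): target, in percent of the substrate charged, at age a, the time a portion of substrate has spent in the mixture. Gamma, with substrate at 0.30 M against 0.20 M and the same partner, interpolates to 9.83 % at 6.00 min, where epsilon reads 9.5 %; the scatter is 0.3 percentage points. So the percent does not follow the substrate concentration in this range. With partner held at 0.50 M in both runs, the rate looks first order in substrate, and you may let each portion age on its own. That is an assumption for the more dilute flasks.

| flask | substrate | partner | remark | time |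
|---|---|---|---|---|
| epsilon | 0.20 M | 0.50 M | run made earlier |  |
| gamma | 0.30 M | 0.50 M | run made earlier |  |
| birch | 0.20 M | 0.500 M | plug flow through a tube for 2.0 h, no back-mixing | 2.0 h |
| oak | 0.20 M | 0.500 M | a closed flask charged with all of it at once and left for 2.0 h | 2.0 h |
| ash | 0.20 M | 0.500 M | one stirred flow tank at steady state, fed with the mixture as stated, mean residence time 2.0 h |  |
| larch | 0.20 M (fed, over 1.60 h) | 0.500 M | all but substrate at the start; substrate goes in evenly over 1.60 h, the run ends at 2.0 h | 2.0 h |

| run | time / min | target / % |
|---|---|---|
| epsilon | 6.00 | 9.5 |
| epsilon | 20.0 | 39.3 |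
| epsilon | 30.0 | 49.2 |
| epsilon | 50.0 | 54.1 |
| epsilon | 80.0 | 45.4 |
| epsilon | 90.0 | 41.8 |
| epsilon | 120 | 30.0 |
| gamma | 0.667 | 0.8 |
| gamma | 2.00 | 2.0 |
| gamma | 3.00 | 3.5 |
| gamma | 5.00 | 7.4 |
| gamma | 8.00 | 14.7 |
| gamma | 10.0 | 19.8 |
| gamma | 12.0 | 23.9 |

(each reading ± 0.3 percentage points)

- the stated concentrations are those of everything mixed, before any reaction; amounts are the same in each set-up
- the numbers in the tables scatter with a standard deviation of 0.3 percentage points
- the feed brings no volume worth counting
- the earlier runs were made in a closed, stirred flask

* the set-up with the highest amount of target at the outlet or at the end, in percent of the substrate put in ("none" if the first two lie within 2 percentage points) (birch / oak / ash / larch / none)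
* amount of target at the outlet or at the end, in percent of the substrate put in, birch
* amount of target at the outlet or at the end, in percent of the substrate put in, oak
* amount of target at the outlet or at the end, in percent of the substrate put in, ash
* amount of target at the outlet or at the end, in percent of the substrate put in, larch

**First instants.** Gamma stands at 2.0 % after 2.00 min and 19.8 % after 10.0 min, so its mean rise per minute grows: something unseen lies between substrate and target.

**Middle.** Epsilon's highest reading is 54.1 % at 50.0 min. Near that age, making and losing target balance.

**End.** Epsilon falls to 41.8 % at 90.0 min and 30.0 % at 120 min, so age now costs target. Birch and oak give their whole charge one age, so you read 30.0 % for both.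

**Larch window.** Substrate enters evenly over 1.60 h, so at 2.0 h the ages spread evenly from 24.0 min to 120 min. Trapezoids over the readings, with 43.3 % interpolated at the young edge, give 45.0 % for the window mean Ȳ, the average of Y(a) over the ages present. That is more than your birch figure. Ash spreads ages exponentially, with a tail past the last reading, so the window gives no figure for it.

**The forecast.** It names larch, with 45 % for larch and 30 %, 30 % and 30 % for birch, oak and ash, “because the material is younger and sits near the maximum”.

**Result.** The best set-up is larch: larch gives 45.4 %, birch 30.0 %, oak 30.0 %, ash 30.1 %.

    substrate → intermediate A (k = 0.0396 min⁻¹)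
    partner + intermediate A ⇌ intermediate B (K = 1.40 M⁻¹, k = 0.00377 M⁻¹ min⁻¹)
    partner + intermediate A → target (k = 0.497 M⁻¹ min⁻¹)
    target ⇌ isomer of the product (K = 21.5, k = 0.0144 min⁻¹)

Larch at 2.00 h holds 41.1 % of isomer of the product, less than the 68.2 % in birch. Ȳ stands 0.40 points under the larch figure. Now move the window to the end of the larch feed, when ages run from zero to 96.0 min. Taking the oldest slice off Ȳ and adding the youngest gives 41.9 %, and larch at 1.60 h holds 42.3 %.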